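The route rests on one Diels–Alder disconnection of the cyclohexane ring. An endo-selective, catalytic enantioselective [4+2] cycloaddition of cyclobutenone with the (E)-silyl dienol ether of tiglic aldehyde closes the carbocycle through the C2–C3 bond (and C4–C5; locants of the 7-oxabicyclo[4.1.0]heptane core) and sets C2, C3 and C4 all-cis. It exploits the fact that O-2, O-3 and the C4 side chain lie on one face of that ring. Ring strain then drives a regioselective Baeyer–Villiger expansion to a cis-fused γ-lactone, whose α-carbon and carbonyl carbon become the methylidene-bearing and carbinol carbons of the side chain. Directed epoxidation and angeloylation finish the synthesis.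

Key step: step 3

Step 1
Reactants: 1 3-bromocyclobutan-1-one
Product: 2 cyclobut-2-en-1-one (cyclobutenone)
Conditions: Bu3N, neat, 23 °C, reduced pressure, product distilled into a −78 °C trap and used as a cold CH2Cl2 solution
Reagents that add atoms: none
Why: E1cB-type β-elimination of HBr from the β-bromo ketone; the volatile strained enone is removed from the ammonium salt as it forms, which should prevent its oligomerisation.

Step 2
Reactants: 3 (E)-2-methylbut-2-enal (tiglic aldehyde)
Product: 4 (E)-triisopropyl[(2-methylbuta-1,3-dien-1-yl)oxy]silane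
Conditions: iPr3SiOTf, Et3N, Et2O, 0 °C → 23 °C
Reagents that add atoms: triisopropylsilyl trifluoromethanesulfonate, CC(C)[Si](OS(=O)(=O)C(F)(F)F)(C(C)C)C(C)C
Why: Silyl dienol ether formation by soft enolisation: the silyl triflate activates the carbonyl and Et3N removes a γ-proton of the s-trans enal, which should place the siloxy group trans to the vinyl group, i.e. the (1E)-diene that can reach the s-cis reactive conformation.

Step 3
Reactants: 2 cyclobut-2-en-1-one; 4 (E)-triisopropyl[(2-methylbuta-1,3-dien-1-yl)oxy]silane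
Product: 5 (1S,5R,6R)-4-methyl-5-[(triisopropylsilyl)oxy]bicyclo[4.2.0]oct-3-en-7-one
Conditions: (S)-3,3-diphenyl-1-(2-methylphenyl)tetrahydro-1H,3H-pyrrolo[1,2-c][1,3,2]oxazaborole (20 mol %), Tf2NH (16 mol %), CH2Cl2, −78 °C
Reagents that add atoms: none
Why: Diels–Alder reaction, a concerted but asynchronous [4+2] cycloaddition of the strain-activated, Lewis-acid-bound enone with the electron-rich diene; the closest known reaction types are the chiral oxazaborolidinium-catalysed Diels–Alder reaction of cyclic enones and the thermal cycloaddition of cyclobutenone. The six-membered carbocycle is closed as an intermolecular [4+2] annulation: the siloxy-bearing diene terminus bonds to the enone α-carbon (C5–C6 of 5, later C2–C3 of the target) and the CH2 terminus to the β-carbon (C1–C2). This regiochemistry follows from the 1-siloxy donor, which puts the largest HOMO coefficient on the unsubstituted diene terminus and outweighs the weaker opposing bias of the 2-methyl group. The cis ring fusion at C1 and C6 follows from suprafacial addition to the cyclic Z-alkene, and the cis relation of the C5 siloxy group to the four-membered ring from the endo transition state combined with the (E)-geometry of the siloxy terminus, so all three new stereocentres should be cis. The absolute configuration is set by the catalyst: in the precomplex the carbonyl binds boron syn to the C=C bond with an α-C–H···O contact and one phenyl group screens the rear face, so the diene should add to the Si face at C-2 of cyclobutenone. The step needs endo and enantiofacial selectivity; the compact dienophile and low temperature should favour endo, and the bulky triisopropylsilyl group should suppress silyl transfer to the acid, which would open an unselective background path.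

Step 4
Reactants: 5 (1S,5R,6R)-4-methyl-5-[(triisopropylsilyl)oxy]bicyclo[4.2.0]oct-3-en-7-one
Product: 6 (3aS,7S,7aR)-6-methyl-7-[(triisopropylsilyl)oxy]-3a,4,7,7a-tetrahydro-1-benzofuran-2(3H)-one
Conditions: H2O2 (30 % aq.), AcOH, 0 °C
Reagents that add atoms: hydrogen peroxide, OO
Why: Baeyer–Villiger oxidation of the strained cyclobutanone, which should be much faster than epoxidation of the trisubstituted alkene under these conditions; the more substituted bridgehead carbon C6 migrates with retention, so the new C–O bond stays cis to the siloxy group and to the CH2 arm.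

Step 5
Reactants: 6 (3aS,7S,7aR)-6-methyl-7-[(triisopropylsilyl)oxy]-3a,4,7,7a-tetrahydro-1-benzofuran-2(3H)-one
Product: 9 (3aS,7S,7aR)-6-methyl-3-methylidene-7-[(triisopropylsilyl)oxy]-3a,4,7,7a-tetrahydro-1-benzofuran-2(3H)-one, via Mannich base 7 (not isolated), via trimethylammonium iodide 8 (not isolated)
Conditions: LiN(iPr)2, THF, −78 °C; CH2=NMe2+ I−, −78 °C → 23 °C; MeI, MeOH, 23 °C; NaHCO3 (aq.), CH2Cl2, 23 °C
Reagents that add atoms: Eschenmoser's salt (N,N-dimethylmethyleneiminium iodide), C=[N+](C)C.[I-]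
Why: α-Methylenation by Mannich reaction of the lithium lactone enolate with Eschenmoser's salt, N-methylation and base-induced β-elimination of trimethylamine (Hofmann-type); no stereocentre is created in 9.

Step 6
Reactants: 9 (3aS,7S,7aR)-6-methyl-3-methylidene-7-[(triisopropylsilyl)oxy]-3a,4,7,7a-tetrahydro-1-benzofuran-2(3H)-one
Product: 10 (3aS,7S,7aR)-6-methyl-3-methylidene-7-[(triisopropylsilyl)oxy]-2,3,3a,4,7,7a-hexahydro-1-benzofuran-2-ol (lactol, mixture of anomers)
Conditions: iBu2AlH (1.1 equiv), CH2Cl2, −78 °C; aq. potassium sodium tartrate (KNaC4H4O6)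
Reagents that add atoms: none
Why: Partial reduction of the lactone with iBu2AlH: the aluminium hemiacetal is stable at −78 °C and 1,2-addition should outrun conjugate reduction, giving the lactol on work-up.

Step 7
Reactants: 10 (3aS,7S,7aR)-6-methyl-3-methylidene-7-[(triisopropylsilyl)oxy]-2,3,3a,4,7,7a-hexahydro-1-benzofuran-2-ol
Product: 11 (1R,2S,6S)-6-[(3S)-3-hydroxyhexa-1,5-dien-2-yl]-3-methyl-2-[(triisopropylsilyl)oxy]cyclohex-3-en-1-ol
Conditions: B-allyldiisopinocampheylborane prepared from (+)-α-pinene (2.2 equiv), Et2O, −78 → −20 °C; then NaOH (3 M), H2O2 (30 %), 0 → 23 °C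
Reagents that add atoms: B-allylbis[(1R,2S,3R,5R)-2,6,6-trimethylbicyclo[3.1.1]hept-3-yl]borane, C=CCB([C@@H]1C[C@@H]2C[C@H]([C@H]1C)C2(C)C)[C@@H]1C[C@@H]2C[C@H]([C@H]1C)C2(C)C
Why: Brown asymmetric allylboration of the lactol through its open 4-hydroxy enal form; in the chair Zimmerman–Traxler transition state the reagent derived from (+)-α-pinene should deliver allyl to the Si face of the aldehyde, which sets the (3S)-carbinol centre under reagent control.

Step 8
Reactants: 11 (1R,2S,6S)-6-[(3S)-3-hydroxyhexa-1,5-dien-2-yl]-3-methyl-2-[(triisopropylsilyl)oxy]cyclohex-3-en-1-ol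
Product: 12 (1R,2S,6S)-6-[(3S)-3-hydroxy-6-methylhepta-1,5-dien-2-yl]-3-methyl-2-[(triisopropylsilyl)oxy]cyclohex-3-en-1-ol
Conditions: second-generation Grubbs catalyst RuCl2(H2IMes)(PCy3)(=CHPh) (5 mol %), 2-methylbut-2-ene/CH2Cl2, 40 °C, sealed vessel
Reagents that add atoms: 2-methylbut-2-ene, CC=C(C)C
Why: Olefin cross-metathesis of the monosubstituted alkene with excess 2-methylbut-2-ene installs the isopropylidene terminus; the 1,1-disubstituted alkene and the trisubstituted alkene of the cyclohexene ring should be too hindered to enter the catalytic cycle.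

Step 9
Reactants: 12 (1R,2S,6S)-6-[(3S)-3-hydroxy-6-methylhepta-1,5-dien-2-yl]-3-methyl-2-[(triisopropylsilyl)oxy]cyclohex-3-en-1-ol
Product: 13 (3S)-2-{(1S,5S,6R)-6-hydroxy-4-methyl-5-[(triisopropylsilyl)oxy]cyclohex-3-en-1-yl}-6-methylhepta-1,5-dien-3-yl acetate
Conditions: Ac2O (1.1 equiv), pyridine, DMAP (5 mol %), CH2Cl2, −20 → 0 °C
Reagents that add atoms: acetic anhydride, CC(=O)OC(C)=O
Why: Site-selective acylation: the hydroxyl on the cyclohexene ring is flanked by the bulky triisopropylsilyl ether and the branched side chain, so the acyclic allylic hydroxyl should be acetylated first with one equivalent of anhydride.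

Step 10
Reactants: 13 (3S)-2-{(1S,5S,6R)-6-hydroxy-4-methyl-5-[(triisopropylsilyl)oxy]cyclohex-3-en-1-yl}-6-methylhepta-1,5-dien-3-yl acetate
Product: 14 (3S)-2-[(1S,5S,6R)-5,6-dihydroxy-4-methylcyclohex-3-en-1-yl]-6-methylhepta-1,5-dien-3-yl acetate
Conditions: HF·pyridine, pyridine, THF, 0 → 23 °C
Reagents that add atoms: none
Why: Fluoride-mediated cleavage of the silyl ether (Si–F bond formation) under buffered, non-basic conditions that should leave the allylic acetate in place and prevent acyl migration.

Step 11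
Reactants: 14 (3S)-2-[(1S,5S,6R)-5,6-dihydroxy-4-methylcyclohex-3-en-1-yl]-6-methylhepta-1,5-dien-3-yl acetate
Product: 15 (3S)-2-[(1R,2R,3R,4S,6S)-2,3-dihydroxy-1-methyl-7-oxabicyclo[4.1.0]heptan-4-yl]-6-methylhepta-1,5-dien-3-yl acetate
Conditions: VO(acac)2 (5 mol %), tBuOOH (1.5 equiv, decane), CH2Cl2, 0 → 23 °C
Reagents that add atoms: tert-butyl hydroperoxide, CC(C)(C)OO
Why: Vanadium-catalysed hydroxyl-directed epoxidation (Sharpless–Michaelson type): the peroxide is delivered from vanadium bound to the allylic hydroxyl (and the cis homoallylic one), so the oxirane should form cis to both hydroxyls and set C1 and C6, while the side-chain alkenes, which carry no free allylic hydroxyl, should stay untouched.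

Step 12
Reactants: 15 (3S)-2-[(1R,2R,3R,4S,6S)-2,3-dihydroxy-1-methyl-7-oxabicyclo[4.1.0]heptan-4-yl]-6-methylhepta-1,5-dien-3-yl acetate; 16 angelic acid, (Z)-2-methylbut-2-enoic acid
Product: 18 (1S,2R,3R,4S,6S)-4-[(3S)-3-acetoxy-6-methylhepta-1,5-dien-2-yl]-1-methyl-7-oxabicyclo[4.1.0]heptane-2,3-diyl bis[(Z)-2-methylbut-2-enoate] (CNP0188566.2), via mixed anhydride 17 (not isolated)
Conditions: 16 (6 equiv), 2,4,6-trichlorobenzoyl chloride, Et3N, toluene, 23 °C, filtration of the ammonium salt; then 15, toluene, 80 °C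
Reagents that add atoms: none
Why: Yamaguchi esterification: each hydroxyl attacks the mixed anhydride at the unhindered angeloyl carbonyl, and the absence of a nucleophilic acyl-transfer catalyst should avoid the addition–elimination path that isomerises angelates to tiglates.

Compound list
1 | 3-bromocyclobutan-1-one | O=C1CC(Br)C1 | starting material
2 | cyclobut-2-en-1-one | O=C1C=CC1 | intermediate
3 | (E)-2-methylbut-2-enal (tiglic aldehyde) | C/C=C(\C)C=O | starting material
4 | (E)-triisopropyl[(2-methylbuta-1,3-dien-1-yl)oxy]silane | C=C/C(C)=C/O[Si](C(C)C)(C(C)C)C(C)C | intermediate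
5 | (1S,5R,6R)-4-methyl-5-[(triisopropylsilyl)oxy]bicyclo[4.2.0]oct-3-en-7-one | O=C1C[C@@H]2CC=C(C)[C@H](O[Si](C(C)C)(C(C)C)C(C)C)[C@H]12 | intermediate
6 | (3aS,7S,7aR)-6-methyl-7-[(triisopropylsilyl)oxy]-3a,4,7,7a-tetrahydro-1-benzofuran-2(3H)-one | O=C1C[C@@H]2CC=C(C)[C@H](O[Si](C(C)C)(C(C)C)C(C)C)[C@@H]2O1 | intermediate
7 | Mannich base: 3-[(dimethylamino)methyl] derivative of 6 (C-3 configuration of no consequence) | O=C1C(CN(C)C)[C@@H]2CC=C(C)[C@H](O[Si](C(C)C)(C(C)C)C(C)C)[C@@H]2O1 | intermediate
8 | trimethylammonium iodide: N-methylated 7 | O=C1C(C[N+](C)(C)C)[C@@H]2CC=C(C)[C@H](O[Si](C(C)C)(C(C)C)C(C)C)[C@@H]2O1.[I-] | intermediate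
9 | (3aS,7S,7aR)-6-methyl-3-methylidene-7-[(triisopropylsilyl)oxy]-3a,4,7,7a-tetrahydro-1-benzofuran-2(3H)-one | O=C1C(=C)[C@@H]2CC=C(C)[C@H](O[Si](C(C)C)(C(C)C)C(C)C)[C@@H]2O1 | intermediate
10 | (3aS,7S,7aR)-6-methyl-3-methylidene-7-[(triisopropylsilyl)oxy]-2,3,3a,4,7,7a-hexahydro-1-benzofuran-2-ol (anomeric mixture) | OC1C(=C)[C@@H]2CC=C(C)[C@H](O[Si](C(C)C)(C(C)C)C(C)C)[C@@H]2O1 | intermediate
11 | (1R,2S,6S)-6-[(3S)-3-hydroxyhexa-1,5-dien-2-yl]-3-methyl-2-[(triisopropylsilyl)oxy]cyclohex-3-en-1-ol | C=C([C@H](CC=C)O)[C@@H]1CC=C(C)[C@H](O[Si](C(C)C)(C(C)C)C(C)C)[C@@H]1O | intermediate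
12 | (1R,2S,6S)-6-[(3S)-3-hydroxy-6-methylhepta-1,5-dien-2-yl]-3-methyl-2-[(triisopropylsilyl)oxy]cyclohex-3-en-1-ol | C=C([C@H](CC=C(C)C)O)[C@@H]1CC=C(C)[C@H](O[Si](C(C)C)(C(C)C)C(C)C)[C@@H]1O | intermediate
13 | (3S)-2-{(1S,5S,6R)-6-hydroxy-4-methyl-5-[(triisopropylsilyl)oxy]cyclohex-3-en-1-yl}-6-methylhepta-1,5-dien-3-yl acetate | C=C([C@H](CC=C(C)C)OC(C)=O)[C@@H]1CC=C(C)[C@H](O[Si](C(C)C)(C(C)C)C(C)C)[C@@H]1O | intermediate
14 | (3S)-2-[(1S,5S,6R)-5,6-dihydroxy-4-methylcyclohex-3-en-1-yl]-6-methylhepta-1,5-dien-3-yl acetate | C=C([C@H](CC=C(C)C)OC(C)=O)[C@@H]1CC=C(C)[C@H](O)[C@@H]1O | intermediate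
15 | (3S)-2-[(1R,2R,3R,4S,6S)-2,3-dihydroxy-1-methyl-7-oxabicyclo[4.1.0]heptan-4-yl]-6-methylhepta-1,5-dien-3-yl acetate | C=C([C@H](CC=C(C)C)OC(C)=O)[C@@H]1C[C@@H]2O[C@]2(C)[C@H](O)[C@@H]1O | intermediate
16 | angelic acid, (Z)-2-methylbut-2-enoic acid | C/C=C(/C)C(=O)O | starting material
17 | (Z)-2-methylbut-2-enoic 2,4,6-trichlorobenzoic anhydride | C/C=C(/C)C(=O)OC(=O)c1c(Cl)cc(Cl)cc1Cl | intermediate
18 | (1S,2R,3R,4S,6S)-4-[(3S)-3-acetoxy-6-methylhepta-1,5-dien-2-yl]-1-methyl-7-oxabicyclo[4.1.0]heptane-2,3-diyl bis[(Z)-2-methylbut-2-enoate] | C=C([C@H](CC=C(C)C)OC(C)=O)[C@@H]1C[C@@H]2O[C@]2(C)[C@H](OC(=O)/C(C)=C\C)[C@@H]1OC(=O)/C(C)=C\C | target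

Total step count: 12. Longest linear sequence: 11 steps (step 1 or step 2, then steps 3–12).

Steps most likely to fail

Step 3. Enantiofacial discrimination may be poor, or silyl transfer from the diene to the acid may start an achiral catalytic cycle and erode the enantiomeric purity. The fallback sets out from 2 and 4 and comes back at 6. The cycloaddition is run without catalyst (CH2Cl2, 23 °C) to give 5 as the racemate, which is taken through step 4 to racemic 6. HF·pyridine frees the alcohol, giving racemic hydroxy lactone F1. Esterification with (S)-2-methoxy-2-phenylacetic acid (EDC·HCl, DMAP, CH2Cl2) gives two diastereomeric esters that are separated by chromatography; the one derived from the (3aS,7S,7aR)-alcohol is mandelate ester F2. K2CO3 in MeOH, followed by mildly acidic work-up to re-close the lactone, releases hydroxy lactone F1 as a single enantiomer, and iPr3SiOTf with 2,6-lutidine returns 6.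

Step 12. The angeloyl group may isomerise to tiglate under the acylation conditions, the hindered C-2 hydroxyl may be acylated incompletely, or the epoxide may open on heating. The fallback sets out from 15 and comes back at 18. Both hydroxyls are esterified with 2-[bis(2,2,2-trifluoroethoxy)phosphoryl]propanoic acid (EDC·HCl, DMAP, CH2Cl2, 0 → 23 °C) to give bis(phosphonopropanoate) F6. A double Still–Gennari olefination (KN(SiMe3)2, 18-crown-6, THF, −78 °C; acetaldehyde) should then build both (Z)-2-methylbut-2-enoates in place.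

Step 9. Acylation may not discriminate between the two secondary hydroxyls, giving the diacetate or the ring acetate. The fallback sets out from 12 and comes back at 14. HF·pyridine removes the silyl ether to give triol F3. 2,2-Dimethoxypropane with pyridinium p-toluenesulfonate should engage only the cis-1,2-diol of the cyclohexene ring, giving acetonide alcohol F4. Ac2O, pyridine and DMAP acetylate the remaining side-chain hydroxyl to give acetonide acetate F5, and 80 % aqueous AcOH at 23 °C removes the acetonide.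

Further compounds
F1 | step 3 | (3aS,7S,7aR)-7-hydroxy-6-methyl-3a,4,7,7a-tetrahydro-1-benzofuran-2(3H)-one | O=C1C[C@@H]2CC=C(C)[C@H](O)[C@@H]2O1
F2 | step 3 | (3aS,7S,7aR)-6-methyl-2-oxo-2,3,3a,4,7,7a-hexahydro-1-benzofuran-7-yl (S)-2-methoxy-2-phenylacetate | O=C1C[C@@H]2CC=C(C)[C@H](OC(=O)[C@@H](OC)c3ccccc3)[C@@H]2O1
F3 | step 9 | (1R,2S,6S)-6-[(3S)-3-hydroxy-6-methylhepta-1,5-dien-2-yl]-3-methylcyclohex-3-ene-1,2-diol | C=C([C@H](CC=C(C)C)O)[C@@H]1CC=C(C)[C@H](O)[C@@H]1O
F4 | step 9 | acetonide (2,2-dimethyl-1,3-dioxolane) of F3 across the ring cis-1,2-diol, side-chain hydroxyl free | C=C([C@H](CC=C(C)C)O)[C@@H]1CC=C(C)[C@@H]2OC(C)(C)O[C@H]12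
F5 | step 9 | acetate of F4 at the side-chain hydroxyl | C=C([C@H](CC=C(C)C)OC(C)=O)[C@@H]1CC=C(C)[C@@H]2OC(C)(C)O[C@H]12
F6 | step 12 | (1S,2R,3R,4S,6S)-4-[(3S)-3-acetoxy-6-methylhepta-1,5-dien-2-yl]-1-methyl-7-oxabicyclo[4.1.0]heptane-2,3-diyl bis{2-[bis(2,2,2-trifluoroethoxy)phosphoryl]propanoate} (mixture of epimers at the phosphonate α-carbons) | C=C([C@H](CC=C(C)C)OC(C)=O)[C@@H]1C[C@@H]2O[C@]2(C)[C@H](OC(=O)C(C)P(=O)(OCC(F)(F)F)OCC(F)(F)F)[C@@H]1OC(=O)C(C)P(=O)(OCC(F)(F)F)OCC(F)(F)F
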